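## Retrosynthetic overview
1. Endgame: C11=C13 is released from its Me2NH adduct, and the C6 ester is cut to epoxyangelic acid 4. The oxirane of 4 is made first, in its own branch, by Sharpless epoxidation.
2. Key disconnection: the furanone ring (C10, O, C3, C2, C1) and the carbocycle C1–C10 are opened together at O–C3, C2–C3 and C3–C4, and C3 is returned as carbon monoxide. This leaves the monocyclic lactone 27, which carries a (Z)-C4 alkenyl iodide and a C10 tertiary ethynyl carbinol.
3. Enabling feature: C3, the enol-ether carbon of the furanone, is a ketone-level carbon without H or branch. It lies between sp2 C4 and C2 and is 1,4 to the tertiary C10–O. The unit O–C3=C2–C1=O is therefore the isomer of a hydroxy-ynone C3(=O)–C2≡C1–C10(OH).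
4. Lactone 25 is cut at C7–C8 and O–C12 into allylboronate 23 (C6 from a Midland reduction) and aldehyde 10 (C10 from Sharpless epoxidation and Red-Al opening).
5. Ring order: oxirane of the side chain, then γ-lactone (C7, C8, O, C12, C11), then carbocycle C1–C10, then furanone. The last two form in one flask, with the furanone last.

Key step: step 18

Assumption: germacrane numbering is used throughout (C1–C10 ring, C11–C13 lactone unit, C14 = methyl on C10, C15 = methyl on C4). C11 of the masked compounds 27–34 is drawn as the expected trans isomer. Its configuration has no consequence because step 21 erases it.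

## Route

Step 1
Reactants: 1 angelic acid
Product: 2 (Z)-2-methylbut-2-en-1-ol
Conditions: LiAlH4, Et2O, 0 °C → rt
Reagents that add atoms: none
Why: Hydride reduction of a carboxylic acid to the primary alcohol, which leaves the trisubstituted Z-alkene untouched and creates no stereocentre.

Step 2
Reactants: 2 (Z)-2-methylbut-2-en-1-ol
Product: 3 [(2R,3S)-2,3-dimethyloxiran-2-yl]methanol
Conditions: Ti(OiPr)4 (10 mol %), D-(−)-DET (12 mol %), t-BuOOH, 4 Å MS, CH2Cl2, −20 °C
Reagents that add atoms: tert-butyl hydroperoxide CC(C)(C)OO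
Why: Sharpless asymmetric epoxidation, in which the D-(−)-tartrate catalyst selects the alkene face that gives 2R,3S and the syn oxygen transfer keeps CH2OH and the C3 methyl cis.

Step 3
Reactants: 3 epoxy alcohol
Product: 4 (2S,3S)-2,3-dimethyloxirane-2-carboxylic acid (epoxyangelic acid)
Conditions: RuCl3·xH2O (2 mol %), NaIO4, CCl4–MeCN–H2O, rt
Reagents that add atoms: sodium periodate [Na+].[O-]I(=O)(=O)=O (net oxygen source); water O (enters through the aldehyde hydrate)
Why: Catalytic ruthenium tetroxide oxidation of a primary alcohol to the acid, which tolerates the epoxide and touches no stereocentre (C2 changes from R to S by priority only).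

Step 4
Reactants: 5 (E)-3-methylpent-2-en-4-yn-1-ol
Product: 6 [(2R,3R)-3-ethynyl-3-methyloxiran-2-yl]methanol
Conditions: Ti(OiPr)4 (10 mol %), D-(−)-DET (12 mol %), t-BuOOH, 4 Å MS, CH2Cl2, −20 °C
Reagents that add atoms: tert-butyl hydroperoxide CC(C)(C)OO
Why: Sharpless asymmetric epoxidation of an E-trisubstituted allylic alcohol, in which D-(−)-tartrate sets the quaternary carbinol carbon (later C10) as 3R.

Step 5
Reactants: 6 epoxy alcohol
Product: 7 (S)-3-methylpent-4-yne-1,3-diol
Conditions: Red-Al, THF, −20 → 0 °C; aq. Rochelle salt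
Reagents that add atoms: none
Why: Hydroxyl-directed Red-Al opening of a 2,3-epoxy alcohol, in which the C1 alkoxyaluminate delivers hydride to C2, so the 1,3-diol forms and the quaternary C–O bond keeps its configuration (R to S by priority only).

Step 6
Reactants: 7 diol
Product: 8 (S)-bis(triethylsilyl) ether of 7
Conditions: TESOTf, 2,6-lutidine, CH2Cl2, −78 → 0 °C
Reagents that add atoms: triethylsilyl triflate CC[Si](CC)(CC)OS(=O)(=O)C(F)(F)F
Why: Silyl triflate silylation, which is reactive enough for the tertiary propargylic hydroxyl and touches no stereocentre.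

Step 7
Reactants: 8 bis-TES ether
Product: 10 (S)-3-methyl-3-(triethylsilyloxy)pent-4-ynal, via alkoxysulfonium chloride 9 (not isolated)
Conditions: (COCl)2, DMSO, CH2Cl2, −78 → −40 °C; Et3N, −78 °C → rt
Reagents that add atoms: none
Why: Swern oxidation applied directly to the silyl ether, in which only the unhindered primary O–SiEt3 is attacked by the chlorosulfonium salt, so the aldehyde forms while the tertiary TES ether stays.

Step 8
Reactants: 11 but-2-yn-1-ol
Product: 13 (Z)-3-iodobut-2-en-1-ol, via cyclic vinylalanate 12 (not isolated)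
Conditions: Red-Al, THF, 0 °C → rt; I2, THF, −78 °C
Reagents that add atoms: iodine II
Why: Hydroxyl-directed trans-hydroalumination of a propargylic alcohol and iodinolysis with retention, in which the five-membered alanate fixes Al (then I) cis to CH2OH and so gives the Z-iodide.

Step 9
Reactants: 13 (Z)-3-iodobut-2-en-1-ol
Product: 14 (Z)-3-iodobut-2-enal
Conditions: MnO2, CH2Cl2, rt, dark
Reagents that add atoms: none
Why: Manganese dioxide oxidation of an allylic alcohol under neutral conditions, which keeps the Z geometry.

Step 10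
Reactants: 14 (Z)-3-iodobut-2-enal; 15 methyl propiolate
Product: 17 methyl (±)-(Z)-4-hydroxy-6-iodohept-5-en-2-ynoate, via lithium acetylide 16 (not isolated)
Conditions: 15, LiHMDS, THF, −78 °C; 14; AcOH, −78 °C
Reagents that add atoms: none
Why: 1,2-Addition of a lithium acetylide to an enal, which forms C6–C7; the carbinol is racemic here and is corrected in steps 11 and 12.

Step 11
Reactants: 17 racemic carbinol
Product: 18 methyl (Z)-6-iodo-4-oxohept-5-en-2-ynoate
Conditions: Dess–Martin periodinane, CH2Cl2, 0 °C
Reagents that add atoms: none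
Why: Dess–Martin oxidation of an allylic and propargylic alcohol under neutral conditions, which spares the iodoalkene and the ynoate.

Step 12
Reactants: 18 alkenyl alkynyl ketone
Product: 20 methyl (4S,5Z)-4-hydroxy-6-iodohept-5-en-2-ynoate, via 9-BBN borinate 19 (not isolated)
Conditions: (S)-Alpine-Borane, THF (concentrated), rt; HOCH2CH2NH2, Et2O, 0 °C
Reagents that add atoms: none
Why: Midland reduction of an alkynyl ketone, in which hydride passes through a boat-like six-membered transition state with the slim alkynyl group next to the pinane methyl, so the reagent from (−)-α-pinene should give the (S)-carbinol (C6).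

Step 13
Reactants: 20 (S)-carbinol
Product: 21 TBS ether of 20
Conditions: TBSOTf, 2,6-lutidine, CH2Cl2, −78 °C
Reagents that add atoms: tert-butyldimethylsilyl triflate CC(C)(C)[Si](C)(C)OS(=O)(=O)C(F)(F)F
Why: Low-temperature silyl triflate protection, which avoids base-induced isomerisation of the γ-hydroxy ynoate and leaves C6 untouched.

Step 14
Reactants: 21 TBS ether
Product: 23 methyl (2Z,4R,5Z)-4-(TBSO)-6-iodo-2-[(pinacolboryl)methyl]hepta-2,5-dienoate, via vinylalane 22 (not isolated)
Conditions: DIBAL-H, HMPA, THF, 0 °C; ICH2Bpin, 0 °C → rt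
Reagents that add atoms: 2-(iodomethyl)-4,4,5,5-tetramethyl-1,3,2-dioxaborolane CC1(C)OB(CI)OC1(C)C
Why: Conjugate syn-hydroalumination of an alkynoate, then boron-ate formation and a Matteson-type 1,2-shift with loss of iodide; H and Al add cis, so C6 ends up cis to CO2Me and trans to CH2B, which is the geometry needed for the anti adduct (C6 changes from S to R by priority only).

Step 15
Reactants: 23 allylboronate; 10 aldehyde
Product: 25 trans-α-methylene-γ-butyrolactone (6R,7R,8S,10S) bearing C6–OTBS and C10–OTES, via pinacol borate 24 (not isolated)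
Conditions: Sc(OTf)3 (10 mol %), toluene, 0 °C → rt; PPTS, toluene, 40 °C
Reagents that add atoms: none
Why: Lewis-acid-catalysed carbonyl allylboration with a 2-alkoxycarbonyl allylboronate followed by lactonisation; the closed chair transition state turns the alkene geometry into the anti C7/C8 relationship (trans-lactone), and A(1,3) strain with CO2Me places C6–H inside, the iodoalkenyl group anti and OTBS outside, so the aldehyde should add to the face that gives 7R,8S.

Step 16
Reactants: 25 bis-silyl lactone
Product: 26 lactone with free C10–OH and C6–OTBS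
Conditions: AcOH–THF–H2O (3:1:1), rt
Reagents that add atoms: none
Why: Selective acidic solvolysis of a TES ether in the presence of the far more acid-stable secondary TBS ether, with no stereocentre touched.

Step 17
Reactants: 26 α-methylene lactone
Product: 27 13-(dimethylamino)-11,13-dihydro lactone (11S)
Conditions: Me2NH (2 M in THF), EtOH, 0 °C → rt
Reagents that add atoms: dimethylamine CNC
Why: Aza-Michael addition, the standard reversible masking of an α-methylene-γ-butyrolactone; protonation of the enolate should place CH2NMe2 trans to the C7 side chain, at a centre that step 21 erases.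

Step 18
Reactants: 27 masked iodo-alkynol lactone
Product: 30 masked TBS-protected furanone macrocycle (6S,7R,8S,10S,11S), via macrocyclic ynone 28 (not isolated), via enaminone 29 (not isolated)
Conditions: PdCl2(PPh3)2 (10 mol %), CuI (10 mol %), Et3N, CO (1 atm), THF, 27 added over 12 h (to ca. 1 mM), 40 °C; vent CO, Me2NH (2 M in THF), rt; AcOH–H2O, rt
Reagents that add atoms: carbon monoxide [C-]#[O+] (C3); water O (oxygen on C1)
Why: Proposed new method: Pd(0) inserts into the (Z)-C4–I bond with retention, CO insertion gives the C3 acyl-palladium, the copper acetylide of C2 is transferred and reductive elimination from the eleven-membered acyl(alkynyl)palladacycle closes the carbocycle as 4-hydroxy-2-ynone 28, after which Me2NH adds to C1 (the β-carbon of the strained ynone), the C10 hydroxyl of enaminone 29 adds to the C3 carbonyl, water is lost and aqueous acid hydrolyses the C1 iminium ion, so that the carbonyl oxygen is transposed from C3 to C1. The closest known reaction types are the intermolecular carbonylative Sonogashira coupling of alkenyl iodides, the carbonylative Stille macrocyclisation, and the secondary-amine-mediated isomerisation of 4-hydroxyalk-2-ynones to 3(2H)-furanones, which has also been run in one pot from a halide, CO and a tertiary ethynyl carbinol; what is new is their use to close a ten-membered ring. Modes of closure: the carbocycle C1–C10 closes by C2–C3 reductive elimination (palladacycle contraction 11 → 10), and the furanone closes by 5-exo-trig attack of O10 on C3=O followed by dehydration. No stereocentre is created, because the C10–O bond is never broken, C6, C7 and C8 are spectators, and the 4Z geometry is carried over from the iodide. The step needs CO insertion before alkynylation, ring closure before oligomerisation, and an acyl-palladium that nothing else captures: direct coupling would give a nine-membered enyne and is shut off by strain, slow addition together with the trans-lactone and the quaternary C10 favours the intramolecular path, and the substrate offers no competitor because O6 is silylated (no butenolide), C11=C13 is masked (no 6-exo acylpalladation or Heck closure), O10–H is tertiary, Et3N is not nucleophilic and Me2NH enters only after CO has been vented. The regiochemistry of the amine addition is fixed by the polarity of the ynone, and release of alkyne strain drives 28 forward.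

Step 19
Reactants: 30 TBS ether
Product: 31 masked furanone macrocycle with free C6–OH
Conditions: HF·pyridine, pyridine–THF, 0 °C → rt
Reagents that add atoms: none
Why: Fluoride-mediated desilylation under mildly acidic conditions, which should suppress base-induced translactonisation; the C6–O bond is not broken (C7 changes from R to S by priority only).

Step 20
Reactants: 31 C6 alcohol; 4 epoxyangelic acid
Product: 33 masked target (C6 epoxyangelate), via mixed anhydride 32 (not isolated)
Conditions: MNBA, Et3N, DMAP, CH2Cl2, rt
Reagents that add atoms: none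
Why: Shiina esterification through the mixed anhydride with 2-methyl-6-nitrobenzoic acid; the acid has no α-hydrogen and cannot epimerise, and acyl transfer to oxygen retains C6.

Step 21
Reactants: 33 masked target
Product: 35 target CNP0258430.1, via methiodide 34 (not isolated)
Conditions: MeI, THF, rt; aq. NaHCO3–CH2Cl2, rt
Reagents that add atoms: none
Why: Exhaustive methylation and Hofmann-type E1cB elimination of the β-ammonio lactone regenerate C11=C13 under conditions that leave epoxide, esters and furanone alone; only the auxiliary C11 centre is erased.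

## Compound list
1 | angelic acid ((Z)-2-methylbut-2-enoic acid) | C/C=C(/C)C(=O)O | starting material
2 | (Z)-2-methylbut-2-en-1-ol | C/C=C(/C)CO | intermediate
3 | [(2R,3S)-2,3-dimethyloxiran-2-yl]methanol | OC[C@@]1(C)O[C@H]1C | intermediate
4 | (2S,3S)-2,3-dimethyloxirane-2-carboxylic acid | OC(=O)[C@@]1(C)O[C@H]1C | intermediate
5 | (E)-3-methylpent-2-en-4-yn-1-ol | C#C/C(C)=C/CO | starting material
6 | [(2R,3R)-3-ethynyl-3-methyloxiran-2-yl]methanol | C#C[C@@]1(C)O[C@@H]1CO | intermediate
7 | (S)-3-methylpent-4-yne-1,3-diol | C#C[C@@](C)(O)CCO | intermediate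
8 | (S)-3-methyl-1,3-bis(triethylsilyloxy)pent-4-yne | C#C[C@@](C)(O[Si](CC)(CC)CC)CCO[Si](CC)(CC)CC | intermediate
9 | dimethyl alkoxysulfonium chloride of the primary oxygen of 8 | C#C[C@@](C)(O[Si](CC)(CC)CC)CCO[S+](C)C.[Cl-] | intermediate
10 | (S)-3-methyl-3-(triethylsilyloxy)pent-4-ynal | C#C[C@@](C)(O[Si](CC)(CC)CC)CC=O | intermediate
11 | but-2-yn-1-ol | CC#CCO | starting material
12 | sodium cyclic vinylalanate (1-oxa-2-aluminacyclopent-3-ene, 3-methyl, two 2-methoxyethoxy groups on Al) | [Na+].CC1=CCO[Al-]1(OCCOC)OCCOC | intermediate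
13 | (Z)-3-iodobut-2-en-1-ol | C/C(I)=C/CO | intermediate
14 | (Z)-3-iodobut-2-enal | C/C(I)=C/C=O | intermediate
15 | methyl propiolate | C#CC(=O)OC | starting material
16 | lithium acetylide of methyl propiolate | [Li+].[C-]#CC(=O)OC | intermediate
17 | methyl (±)-(Z)-4-hydroxy-6-iodohept-5-en-2-ynoate | C/C(I)=C/C(O)C#CC(=O)OC | intermediate
18 | methyl (Z)-6-iodo-4-oxohept-5-en-2-ynoate | C/C(I)=C/C(=O)C#CC(=O)OC | intermediate
19 | 9-BBN borinate of 20 | C/C(I)=C/[C@H](OB1C2CCCC1CCC2)C#CC(=O)OC | intermediate
20 | methyl (4S,5Z)-4-hydroxy-6-iodohept-5-en-2-ynoate | C/C(I)=C/[C@H](O)C#CC(=O)OC | intermediate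
21 | methyl (4S,5Z)-4-(tert-butyldimethylsilyloxy)-6-iodohept-5-en-2-ynoate | C/C(I)=C/[C@H](O[Si](C)(C)C(C)(C)C)C#CC(=O)OC | intermediate
22 | α-(diisobutylalumino) dienoate (Al on C11, cis to H7) | COC(=O)/C([Al](CC(C)C)CC(C)C)=C\[C@@H](O[Si](C)(C)C(C)(C)C)/C=C(/C)I | intermediate
23 | methyl (2Z,4R,5Z)-4-(TBSO)-6-iodo-2-[(4,4,5,5-tetramethyl-1,3,2-dioxaborolan-2-yl)methyl]hepta-2,5-dienoate | COC(=O)/C(CB1OC(C)(C)C(C)(C)O1)=C\[C@@H](O[Si](C)(C)C(C)(C)C)/C=C(/C)I | intermediate
24 | C8–O–Bpin borate of the anti homoallylic alcohol (open hydroxy ester form of 25) | C=C(C(=O)OC)[C@H]([C@H](C[C@](C)(O[Si](CC)(CC)CC)C#C)OB1OC(C)(C)C(C)(C)O1)[C@@H](O[Si](C)(C)C(C)(C)C)/C=C(/C)I | intermediate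
25 | (6R,7R,8S,10S)-trans-α-methylene-γ-butyrolactone; C7 bears CH(OTBS)–CH=C(CH3)I (Z); C8 bears CH2–C(CH3)(OTES)–C≡CH | C=C1C(=O)O[C@@H](C[C@](C)(O[Si](CC)(CC)CC)C#C)[C@@H]1[C@@H](O[Si](C)(C)C(C)(C)C)/C=C(/C)I | intermediate
26 | 25 with free C10–OH | C=C1C(=O)O[C@@H](C[C@](C)(O)C#C)[C@@H]1[C@@H](O[Si](C)(C)C(C)(C)C)/C=C(/C)I | intermediate
27 | (11S)-13-dimethylamino-11,13-dihydro derivative of 26 | CN(C)C[C@H]1C(=O)O[C@@H](C[C@](C)(O)C#C)[C@@H]1[C@@H](O[Si](C)(C)C(C)(C)C)/C=C(/C)I | intermediate
28 | ten-membered (4Z)-4-en-1-yn-3-one with C10–OH, C6–OTBS and the masked trans-8,12-lactone | CN(C)C[C@H]1C(=O)O[C@H]2C[C@](C)(O)C#CC(=O)/C(C)=C\[C@H](O[Si](C)(C)C(C)(C)C)[C@H]12 | intermediate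
29 | C1-dimethylamino enaminone of 28 (C10 and C3 cis on C1=C2) | CN(C)C[C@H]1C(=O)O[C@H]2C[C@](C)(O)/C(N(C)C)=C\C(=O)/C(C)=C\[C@H](O[Si](C)(C)C(C)(C)C)[C@H]12 | intermediate
30 | (6S,7R,8S,10S,11S)-3,10-epoxy-1-oxogermacra-2,4Z-dien-8,12-olide, 6-OTBS, 13-NMe2 | CN(C)C[C@H]1C(=O)O[C@H]2C[C@]3(C)OC(=CC3=O)/C(C)=C\[C@H](O[Si](C)(C)C(C)(C)C)[C@H]12 | intermediate
31 | 30 with free C6–OH | CN(C)C[C@H]1C(=O)O[C@H]2C[C@]3(C)OC(=CC3=O)/C(C)=C\[C@H](O)[C@H]12 | intermediate
32 | mixed anhydride of 4 and 2-methyl-6-nitrobenzoic acid | O=C(OC(=O)[C@@]1(C)O[C@H]1C)c1c(C)cccc1[N+](=O)[O-] | intermediate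
33 | C6 (2S,3S)-epoxyangelate of 31 | CN(C)C[C@H]1C(=O)O[C@H]2C[C@]3(C)OC(=CC3=O)/C(C)=C\[C@H](OC(=O)[C@@]3(C)O[C@H]3C)[C@H]12 | intermediate
34 | trimethylammonium iodide (methiodide) of 33 | C[N+](C)(C)C[C@H]1C(=O)O[C@H]2C[C@]3(C)OC(=CC3=O)/C(C)=C\[C@H](OC(=O)[C@@]3(C)O[C@H]3C)[C@H]12.[I-] | intermediate
35 | CNP0258430.1 (6S,7R,8S,10S,2'S,3'S) | C=C1C(=O)O[C@H]2C[C@]3(C)OC(=CC3=O)/C(C)=C\[C@H](OC(=O)[C@@]3(C)O[C@H]3C)[C@H]12 | target

## Count and risks
Total steps: 21. Longest linear sequence: 14 steps (steps 8–21, from 11).

**1. Step 18.**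
- What may go wrong: transfer of the acetylide and reductive elimination across the ring may be slower than intermolecular coupling, which would lead to oligomers. Slow retro-Michael loss of Me2NH could also divert the acyl-palladium to an amide.

**2. Step 15.**
- What may go wrong: the hindered boronate may add slowly, so the β-silyloxy aldehyde could eliminate. The C6 centre may also discriminate poorly between the two faces of the allyl unit.

**3. Step 20.**
- What may go wrong: acylation of the hindered C6–OH in the bridged macrocycle by an α-quaternary acid may be sluggish, which would leave time for acyl migration of the lactone to O6.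
- Fallback: it sets out from 26 and comes back at 33, with the ester installed on the flexible monocycle.
  - HF·pyridine gives the C6,C10-diol lactone F1.
  - Shiina esterification with 4 acylates only the secondary hydroxyl and gives the epoxyangelate F2.
  - Me2NH gives the masked epoxyangelate F3.
  - The conditions of step 18 carry F3 through the ester-bearing macrocyclic ynone F4 and the ester-bearing enaminone F5 to 33.

## Further compounds
F1 | step 20 | C6,C10-diol lactone | C=C1C(=O)O[C@@H](C[C@](C)(O)C#C)[C@@H]1[C@@H](O)/C=C(/C)I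
F2 | step 20 | C6 epoxyangelate of F1 | C=C1C(=O)O[C@@H](C[C@](C)(O)C#C)[C@@H]1[C@@H](OC(=O)[C@@]2(C)O[C@H]2C)/C=C(/C)I
F3 | step 20 | Me2NH adduct of F2 | CN(C)C[C@H]1C(=O)O[C@@H](C[C@](C)(O)C#C)[C@@H]1[C@@H](OC(=O)[C@@]2(C)O[C@H]2C)/C=C(/C)I
F4 | step 20 | ester-bearing macrocyclic ynone | CN(C)C[C@H]1C(=O)O[C@H]2C[C@](C)(O)C#CC(=O)/C(C)=C\[C@H](OC(=O)[C@@]3(C)O[C@H]3C)[C@H]12
F5 | step 20 | ester-bearing enaminone | CN(C)C[C@H]1C(=O)O[C@H]2C[C@](C)(O)/C(N(C)C)=C\C(=O)/C(C)=C\[C@H](OC(=O)[C@@]3(C)O[C@H]3C)[C@H]12
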